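All runs are simulated from invented constants; scatter was added.

8 % of the charge stood as left-handed product at 20.0 h in zeta, and 8 % stood in gamma at 20.0 h, although gamma held 0.11 M of each substrate against 0.070 M in zeta. Your hunch, a saturated catalyst turning over at a fixed molar rate, asks for a lower percentage in gamma, and these readings do not show one.

| flask | left-handed substrate | right-handed substrate | partner | free catalyst | remark | time |
|---|---|---|---|---|---|---|
| zeta | 0.070 M | 0.070 M | 0.10 M | 0.50 mM | run made earlier |  |
| gamma | 0.11 M | 0.11 M | 0.10 M | 0.50 mM | run made earlier |  |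
| epsilon | 0.050 M | 0.050 M | 0.10 M | 0.75 mM | run made earlier |  |
| flask | 0.050 M | 0.050 M | 0.100 M | 0.50 mM |  | 25 h |

| run | time / h | left-handed product / % | right-handed product / % |
|---|---|---|---|
| zeta | 1.50 | 3 | 0 |
| zeta | 2.50 | 3 | 0 |
| zeta | 4.00 | 2 | 2 |
| zeta | 8.00 | 4 | 1 |
| zeta | 12.0 | 4 | 2 |
| zeta | 20.0 | 8 | 1 |
| gamma | 3.00 | 2 | 1 |
| gamma | 6.00 | 5 | 2 |
| gamma | 10.0 | 6 | 2 |
| gamma | 12.0 | 5 | 0 |
| gamma | 15.0 | 5 | 0 |
| gamma | 20.0 | 8 | 0 |
| epsilon | 4.00 | 3 | 0 |
| epsilon | 8.00 | 8 | 2 |
| epsilon | 12.0 | 11 | 0 |
| epsilon | 15.0 | 12 | 2 |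
| epsilon | 20.0 | 15 | 1 |

(each reading ± 1.5 percentage points)

- free catalyst is single-handed; left-handed substrate and right-handed substrate are mirror images of each other, charged as a racemate, each of them at the stated concentration
- the analysis behind the earlier runs scatters by 1.5 percentage points, standard deviation
- an excess is below zero if the other one leads

- excess of left-handed product over right-handed product in the product at 30 min
- excess of left-handed product over right-handed product in the product at 25 h
- part of the left-handed substrate and right-handed substrate charged together that has reacted at 25 h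

The concentration worth following is therefore the catalyst. Dividing the share of left-handed product by catalyst charge and time gives 8.00 L mol⁻¹ h⁻¹ for zeta, 8.00 L mol⁻¹ h⁻¹ for gamma and 10.0 L mol⁻¹ h⁻¹ for epsilon, which has more catalyst. With a scatter of 1.5 percentage points, these lie in one band. Their mean, 8.67 L mol⁻¹ h⁻¹, is the yield constant, a pseudo-first-order constant per unit of catalyst. For the flask, with 0.50 mM of catalyst over 25 h, it gives 10.8 % left-handed product. The right-handed readings, none above 2 %, are too near the scatter to carry a constant, so this reckoning stops there.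

The forecast, reasoning “so the rate is first order in substrate”, gave 78 % (58 % to 93 %), 75 % (58 % to 90 %) and 11 % reacted (9 % to 14 %).

The flask gives 75.1 %, 81.1 % and 14.5 %.

    free catalyst + left-handed substrate ⇌ catalyst intermediate A (K = 60.0 L mol⁻¹, k = 0.0900 L mol⁻¹ s⁻¹)
    free catalyst + right-handed substrate ⇌ catalyst intermediate B (K = 10.0 L mol⁻¹, k = 3.10 L mol⁻¹ s⁻¹)
    partner + catalyst intermediate A → free catalyst + left-handed product (k = 0.00830 L mol⁻¹ s⁻¹)
    partner + catalyst intermediate B → free catalyst + right-handed product (k = 0.00360 L mol⁻¹ s⁻¹)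
    left-handed substrate ⇌ right-handed substrate (k = 2.80 × 10⁻⁵ s⁻¹)
    partner → decomposed reagent (k = 9.40 × 10⁻⁶ s⁻¹)
    2 free catalyst → spent catalyst (k = 0.00670 L mol⁻¹ s⁻¹)

The flask's left-handed product of 12.8 % reads back as a constant of 10.3 L mol⁻¹ h⁻¹, above the reckoned 8.67 L mol⁻¹ h⁻¹. The flask's excess of 81.1 % at 25 h stands because catalyst intermediate B falls back to free catalyst and right-handed substrate: in the run with that return struck out, the excess is −98.3 %, so right-handed product leads there. The neighbour with 2.0 × 10⁻⁴ M of free catalyst has the same partner charge, and 10.3 L mol⁻¹ h⁻¹ gives it 5.13 % left-handed product. It computes to 5.58 %, with 6.30 % reacted.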